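## The problem

Juglanin A (17) is a cyclic diaryl ether heptanoid. A seven-carbon chain, C1 to C7 with a ketone at C3, runs from the carbon of anisole ring A that is meta to the ether oxygen to the carbon of ring B that is para to it. Chain, ether oxygen and the two arene edges therefore form a 15-membered oxa-metaparacyclophane, and closing this bent ring without feeding oligomers is the first task. The second is ring B: it is 1,2,3,4-tetrasubstituted with three contiguous, different oxygen functions (aryl ether, methyl ether, free phenol next to C7). The diaryl ether must therefore be made at one defined oxygen and the phenol beside the chain kept distinct. The target has no stereocentre, so any centre or alkene geometry created on the way needs no control and only has to be removable. The parts that will not take rough treatment are the electron-rich free phenol, the ketone (enolisable at C2 and C4), and, in an open precursor, an aliphatic aldehyde and a terminal alkyne. The enabling feature is that C3 bears oxygen and has C4–C5 beside it. At the allylic alcohol level, C3(OH)–C4=C5 is what results from joining an aldehyde carbon C3 on a three-carbon arm of ring A to the terminal alkyne carbon C4 of a four-carbon arm on ring B.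

## Retrosynthesis

**17 from 16.** No skeletal bond is cut. The saturated C4–C5 unit and the free phenol of 17 are both traced to the benzyl-protected E-enone 16. One hydrogenation over palladium saturates the alkene and removes the benzyl group, so the protecting group costs no step of its own. The forward reaction must leave the aliphatic ketone and the diaryl ether alone, which mild hydrogenation does.

**16 from 15 from 14.** The enone is taken back to the allylic alcohol 15 and this to its triethylsilyl ether 14. Both are oxidation-level or protecting-group changes. The C3 carbinol is the only alcohol in 15 and is allylic, so the oxidation has no selectivity problem, and the racemic centre disappears here.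

**14 from 13 (key cut, C3–C4).** The macrocycle is opened between C3 and C4, giving the ynal 13: an open diaryl ether with a propanal arm on ring A and a butynyl arm on ring B.
- Against closing at the ether oxygen: both rings are electron-rich and unactivated, so a ring-closing diaryl ether synthesis would need forcing copper chemistry.
- Against closing at C4=C5 by olefin metathesis: this would reach 16 directly and save two steps, but it needs a polymerisation-prone aryl vinyl ketone and a reversible closure of a strained ring.
- Against enolate closures at C2–C3 or C3–C4: these need regiocontrolled enolisation of a ketone with two similar α-methylenes.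
- For the chosen cut: both termini are neutral, a metal gathers them before the bond forms, the step is irreversible, and the oxidation pattern maps onto the ketone.

The forward step must bond C3 to the terminal alkyne carbon and must outrun intermolecular coupling.

**13 from 12.** The aldehyde is masked as a 1,3-dioxolane. This allows the alkyne arm to be installed with an organolithium and unmasked with base before the aldehyde exists. Mild aqueous acid then releases 13 just before the key step.

**12 from 9 and 10 (via 11); 9 from 8 from 7.** The butynyl arm is cut at C6–C7: benzylic bromide 9 plus the propargyl anion of silylpropyne 10. C7 is the benzylic carbon, and it derives from the aldehyde that was used to build ring B, so the electrophile is reached by reduction (8) and bromination (9). The silyl group directs alkylation to the propargylic carbon and comes off in the same flask (11 to 12).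

**7 from 5 and 6.** The ring A arm is cut at the aryl–C1 bond: aryl bromide 5 plus the three-carbon zinc reagent 6, which carries the aldehyde as its acetal (Negishi coupling). A Heck arylation delivering the free aldehyde directly would be one step shorter on paper. It was set aside because it would have to be run late, in the presence of the alkyne, and gives regioisomeric aldehydes. The zinc reagent is regiospecific, tolerates the aryl aldehyde of 5, and removes the aryl bromide before any organolithium is used.

**5 from 4 from 2 and 3.** The diaryl ether is cut on the ring A side of oxygen: phenol 2 plus boronic acid 3 (Chan–Lam), then benzylation of the remaining phenol. Cutting on the ring B side would need an electrophilic ring B carbon flanked by a methoxy group, for which no simple partner exists. In 2 the hydroxyl para to the aldehyde is free and the more acidic, while the ortho hydroxyl is hydrogen-bonded to the aldehyde. The copper coupling at room temperature leaves the C–Br bond of 3 untouched for the later Negishi step.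

**2 from 1.** The formyl carbon is removed. Compound 1 is symmetric and its two activated positions are equivalent, so formylation can give only one aldehyde. This aldehyde both differentiates the two phenols and becomes C7.

## Roads not taken

**Alternative 1:** Cut B2–B3 and B4–B5 of ring B together with the macrocycle. The precursor A1 carries a 3-aryloxy-4-methoxyfuran on ring A's oxygen and, at the end of the ketone-bearing chain, a conjugated ynal. On heating at high dilution the furan adds across the alkyne, creating an oxygen bridge between B2 and B5. This bridge opens in the same flask to give the phenol A2, a B3-formyl juglanin A.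
- Merits: the tetrasubstituted ring B, its phenol and the macrocycle arise in one operation. No phenol protecting group is needed. Only a decarbonylation separates A2 from the target, which is a shorter end game than the three steps of the chosen plan.
- Weak points: an unsymmetrical 3,4-dioxygenated furan with free α-positions is acid-labile and has no short synthesis. The cycloaddition is reversible, has no short tether to help it, and can occur in two orientations. The bridge can open toward B5 or B2. The extra formyl group needs a stoichiometric rhodium decarbonylation.
- Comparison: in convergence and end-game length Alternative 1 is better. The chosen plan sets against it precursors made from commercial arenes by standard reactions, a single regiochemical question with a known answer, and a key step belonging to an established reaction class.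

**Alternative 2:** Cut A1–A2 and A5–A6, so that ring A is assembled inside the macrocycle. The precursor A3 is an aryl ether of ring B with a 3-methoxybuta-1,3-dien-2-yl group, and its chain ends in a terminal ynone beside a ketal-protected C3. Heating closes a cyclohexadiene ring and the 15-membered ring at once (a type 2 intramolecular Diels–Alder reaction). A quinone oxidant added to the same flask aromatises the new ring to A4, the O-benzyl 1-oxo 3-ketal of juglanin A.
- Merits: no metal is needed, the reaction is thermal, and ring A appears with all three substituents in place.
- Weak points: regiochemistry rests on the small donor difference between methoxy and aryloxy on the diene, and in a ring this large the tether enforces nothing. The dienyl aryl ether and the β-ketal ynone in A3 are both fragile and hard to make. A4 has a superfluous C1 ketone in a 1,3-relationship to C3, which must be removed before the ketal is opened.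
- Comparison: the end game from A4 (benzylic deoxygenation with debenzylation, then ketal hydrolysis) is no longer than the chosen one, so on step count after the key step the two are level. The chosen plan wins on access to the precursor and on having one selectivity issue controlled by a ligand rather than by substrate electronics.

**Alternative 3:** Cut C6–C7. The precursor A5 has an ortho-hydroxybenzyl alcohol on ring B and, on ring A, the chain as a silyl dienol ether (C3–O–Si, C3=C4, C5=C6). Irradiation near 300 nm dehydrates ring B to its ortho-quinone methide form. Its methylene C7 is attacked by the terminal carbon C6, and fluoride work-up gives the enone A6, 4,5-didehydro juglanin A.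
- Merits: the phenol is the reactive handle, so it needs no protection. A6 is one hydrogenation from the target, the shortest end game of all four plans.
- Weak points: a silyl dienol ether must be made and kept in a molecule with a free phenol and a benzylic alcohol. Quinone methides react with enol ethers mainly by hetero-Diels–Alder addition to chromans. Attack can also come from C4. The enone in A6 absorbs in the same spectral window.
- Comparison: Alternative 3 is better in protecting-group economy and end-game length. The chosen plan has a closure whose regiochemistry and geometry have a predictable basis, and a precursor in which no two functional groups are mutually incompatible.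

Key step: step 9

Remark on the chemistry: compounds 14 and 15 are racemic at C3 (one enantiomer drawn), which does not matter because C3 becomes the ketone carbon. Reagent 6 is taken as its commercial THF solution.

## Route

Step 1
Reactants: 1 2-methoxyresorcinol (2-methoxybenzene-1,3-diol)
Product: 2 2,4-dihydroxy-3-methoxybenzaldehyde
Conditions: POCl3, DMF, MeCN, 0 °C to rt; then H2O, 50 °C
Reagents that add atoms: N,N-dimethylformamide, CN(C)C=O; water, O
Why: Vilsmeier–Haack formylation; the two activated positions of 1 are equivalent, each ortho to one hydroxyl and para to the other, so a single aldehyde should form, as with resorcinol itself.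

Step 2
Reactants: 2 2,4-dihydroxy-3-methoxybenzaldehyde; 3 (5-bromo-2-methoxyphenyl)boronic acid
Product: 4 4-(5-bromo-2-methoxyphenoxy)-2-hydroxy-3-methoxybenzaldehyde
Conditions: Cu(OAc)2 (1 equiv), pyridine, 4 Å MS, CH2Cl2, dry air (terminal oxidant), rt; 3 in excess
Reagents that add atoms: none
Why: Chan–Lam O-arylation; the 2-hydroxyl is hydrogen-bonded to the aldehyde and flanked on both sides, so the free and more acidic 4-hydroxyl should couple, and the C–Br bond is inert to copper at room temperature.

Step 3
Reactants: 4 4-(5-bromo-2-methoxyphenoxy)-2-hydroxy-3-methoxybenzaldehyde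
Product: 5 2-(benzyloxy)-4-(5-bromo-2-methoxyphenoxy)-3-methoxybenzaldehyde
Conditions: BnBr, K2CO3, DMF, 60 °C
Reagents that add atoms: benzyl bromide, BrCc1ccccc1
Why: Williamson ether synthesis on the only remaining phenol; warming in DMF breaks the hydrogen bond to the aldehyde, as is routine for salicylaldehydes.

Step 4
Reactants: 5 2-(benzyloxy)-4-(5-bromo-2-methoxyphenoxy)-3-methoxybenzaldehyde; 6 [2-(1,3-dioxolan-2-yl)ethyl]zinc bromide
Product: 7 2-(benzyloxy)-4-{5-[2-(1,3-dioxolan-2-yl)ethyl]-2-methoxyphenoxy}-3-methoxybenzaldehyde
Conditions: Pd(OAc)2 (cat.), SPhos (2-dicyclohexylphosphino-2',6'-dimethoxybiphenyl), THF, rt to 45 °C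
Reagents that add atoms: none
Why: Negishi sp2–sp3 cross-coupling; alkylzinc halides do not add to aryl aldehydes without Lewis acid activation, and the electron-rich biaryl phosphine lets zerovalent palladium insert into the electron-rich C–Br bond and favours reductive elimination over β-hydride loss.

Step 5
Reactants: 7 2-(benzyloxy)-4-{5-[2-(1,3-dioxolan-2-yl)ethyl]-2-methoxyphenoxy}-3-methoxybenzaldehyde
Product: 8 [2-(benzyloxy)-4-{5-[2-(1,3-dioxolan-2-yl)ethyl]-2-methoxyphenoxy}-3-methoxyphenyl]methanol
Conditions: NaBH4, MeOH/THF, 0 °C
Reagents that add atoms: none
Why: Borohydride reduction of an aryl aldehyde; the acetal and ethers are inert.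

Step 6
Reactants: 8 [2-(benzyloxy)-4-{5-[2-(1,3-dioxolan-2-yl)ethyl]-2-methoxyphenoxy}-3-methoxyphenyl]methanol
Product: 9 2-(benzyloxy)-1-(bromomethyl)-4-{5-[2-(1,3-dioxolan-2-yl)ethyl]-2-methoxyphenoxy}-3-methoxybenzene
Conditions: CBr4, PPh3, CH2Cl2, 0 °C; used directly
Reagents that add atoms: carbon tetrabromide, BrC(Br)(Br)Br
Why: Appel bromination; the neutral conditions spare the dioxolane, which acidic brominating agents would endanger.

Step 7
Reactants: 9 2-(benzyloxy)-1-(bromomethyl)-4-{5-[2-(1,3-dioxolan-2-yl)ethyl]-2-methoxyphenoxy}-3-methoxybenzene; 10 1-(trimethylsilyl)propyne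
Product: 12 2-(2-{3-[3-(benzyloxy)-4-(but-3-yn-1-yl)-2-methoxyphenoxy]-4-methoxyphenyl}ethyl)-1,3-dioxolane, via trimethylsilyl alkyne 11 (not isolated)
Conditions: 10, n-BuLi, THF, −78 °C; then 9, −78 to 0 °C; then MeOH, K2CO3 (cat.), rt
Reagents that add atoms: none
Why: Propargylic alkylation of a benzylic bromide by 3-lithio-1-(trimethylsilyl)propyne, the silyl group directing attack through the propargylic carbon, followed by base-catalysed methanolysis of the C–Si bond; no aryl halide or carbonyl group is left to interfere.

Step 8
Reactants: 12 2-(2-{3-[3-(benzyloxy)-4-(but-3-yn-1-yl)-2-methoxyphenoxy]-4-methoxyphenyl}ethyl)-1,3-dioxolane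
Product: 13 3-{3-[3-(benzyloxy)-4-(but-3-yn-1-yl)-2-methoxyphenoxy]-4-methoxyphenyl}propanal
Conditions: 1 M aq. HCl, THF, rt
Reagents that add atoms: water, O
Why: Acid-catalysed acetal hydrolysis; benzyl and methyl ethers and the terminal alkyne are stable to dilute acid, and the aldehyde is released only now so that it meets neither base nor organometallics.

Step 9
Reactants: 13 3-{3-[3-(benzyloxy)-4-(but-3-yn-1-yl)-2-methoxyphenoxy]-4-methoxyphenyl}propanal
Product: 14 macrocyclic (E)-allylic triethylsilyl ether, i.e. O-benzyl juglanin A with C3 as CH–OSiEt3 and an E C4=C5 double bond (racemic)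
Conditions: Ni(cod)2 (20 mol%), IMes (1,3-dimesitylimidazol-2-ylidene, 20 mol%), Et3SiH (3 equiv), THF, rt; 13 added by syringe pump, final concentration about 0.005 M
Reagents that add atoms: triethylsilane, CC[SiH](CC)CC
Why: This is a nickel-catalysed reductive alkyne–aldehyde coupling with a silane run as a macrocyclisation; the closest known reaction type is the carbene–nickel/triethylsilane reductive macrocyclisation of terminal ynals to endocyclic E-allylic silyl ethers. Zerovalent nickel bearing IMes binds the alkyne and the aldehyde of 13 and undergoes oxidative cyclisation to a five-membered oxanickelacycle in which the C3–C4 bond is made; sigma-bond metathesis of the Ni–O bond with Et3SiH forms the O–Si bond and a vinylnickel hydride, and reductive elimination places hydrogen on C5 and returns zerovalent nickel. The 15-membered ring closes in the endocyclic mode, both alkyne carbons C4 and C5 becoming ring members. The E geometry follows from cis addition of C3 and hydrogen across the alkyne. The one new stereocentre, C3, forms without control from an achiral substrate, so 14 is racemic, and the centre is erased in step 11. The selectivity needed is bond formation at the terminal carbon C4 and not at C5, which would give a 14-membered ring with an exocyclic methylene; the unhindered C–H terminus and the small IMes ligand place the terminal carbon next to the aldehyde carbon in the metallacycle. Slow addition at high dilution should keep ring closure ahead of intermolecular coupling and alkyne oligomerisation, and the benzyl, methyl and diaryl ethers are inert to zerovalent nickel at room temperature.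

Step 10
Reactants: 14 macrocyclic (E)-allylic triethylsilyl ether
Product: 15 macrocyclic (E)-allylic alcohol, i.e. O-benzyl-4,5-didehydro-3-deoxo-3-hydroxyjuglanin A (racemic)
Conditions: TBAF, THF, 0 °C
Reagents that add atoms: none
Why: Fluoride cleavage of a triethylsilyl ether; no other fluoride-labile group is present.

Step 11
Reactants: 15 macrocyclic (E)-allylic alcohol
Product: 16 O-benzyl-4,5-didehydrojuglanin A (macrocyclic E-enone)
Conditions: activated MnO2 (excess), CH2Cl2, rt
Reagents that add atoms: none
Why: Manganese dioxide oxidation of the only, allylic, alcohol; the reagent does not touch the benzyl ether or the electron-rich arenes, and the racemic centre is removed.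

Step 12
Reactants: 16 O-benzyl-4,5-didehydrojuglanin A
Product: 17 juglanin A
Conditions: H2 (1 atm), Pd/C (10 wt% Pd), EtOAc, rt
Reagents that add atoms: none
Why: Catalytic hydrogenation saturates the conjugated alkene and hydrogenolyses the benzyl ether in one operation; an aliphatic ketone and a diaryl ether are not reduced under these conditions.

## Compound list

1 | 2-methoxyresorcinol | COc1c(O)cccc1O | starting material
2 | 2,4-dihydroxy-3-methoxybenzaldehyde | O=Cc1ccc(O)c(OC)c1O | intermediate
3 | (5-bromo-2-methoxyphenyl)boronic acid | COc1ccc(Br)cc1B(O)O | starting material
4 | 4-(5-bromo-2-methoxyphenoxy)-2-hydroxy-3-methoxybenzaldehyde | O=Cc1ccc(Oc2cc(Br)ccc2OC)c(OC)c1O | intermediate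
5 | 2-(benzyloxy)-4-(5-bromo-2-methoxyphenoxy)-3-methoxybenzaldehyde | O=Cc1ccc(Oc2cc(Br)ccc2OC)c(OC)c1OCc1ccccc1 | intermediate
6 | [2-(1,3-dioxolan-2-yl)ethyl]zinc bromide | Br[Zn]CCC1OCCO1 | starting material
7 | 2-(benzyloxy)-4-{5-[2-(1,3-dioxolan-2-yl)ethyl]-2-methoxyphenoxy}-3-methoxybenzaldehyde | O=Cc1ccc(Oc2cc(CCC3OCCO3)ccc2OC)c(OC)c1OCc1ccccc1 | intermediate
8 | [2-(benzyloxy)-4-{5-[2-(1,3-dioxolan-2-yl)ethyl]-2-methoxyphenoxy}-3-methoxyphenyl]methanol | OCc1ccc(Oc2cc(CCC3OCCO3)ccc2OC)c(OC)c1OCc1ccccc1 | intermediate
9 | 2-(benzyloxy)-1-(bromomethyl)-4-{5-[2-(1,3-dioxolan-2-yl)ethyl]-2-methoxyphenoxy}-3-methoxybenzene | BrCc1ccc(Oc2cc(CCC3OCCO3)ccc2OC)c(OC)c1OCc1ccccc1 | intermediate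
10 | 1-(trimethylsilyl)propyne | CC#C[Si](C)(C)C | starting material
11 | {4-[2-(benzyloxy)-4-{5-[2-(1,3-dioxolan-2-yl)ethyl]-2-methoxyphenoxy}-3-methoxyphenyl]but-1-yn-1-yl}trimethylsilane | C[Si](C)(C)C#CCCc1ccc(Oc2cc(CCC3OCCO3)ccc2OC)c(OC)c1OCc1ccccc1 | intermediate (not isolated)
12 | 2-(2-{3-[3-(benzyloxy)-4-(but-3-yn-1-yl)-2-methoxyphenoxy]-4-methoxyphenyl}ethyl)-1,3-dioxolane | C#CCCc1ccc(Oc2cc(CCC3OCCO3)ccc2OC)c(OC)c1OCc1ccccc1 | intermediate
13 | 3-{3-[3-(benzyloxy)-4-(but-3-yn-1-yl)-2-methoxyphenoxy]-4-methoxyphenyl}propanal | COc1ccc(CCC=O)cc1Oc1ccc(CCC#C)c(OCc2ccccc2)c1OC | intermediate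
14 | macrocyclic (E)-allylic triethylsilyl ether (racemic, one enantiomer drawn) | COc1ccc2cc1Oc1ccc(c(OCc3ccccc3)c1OC)CC/C=C/[C@@H](O[Si](CC)(CC)CC)CC2 | intermediate
15 | macrocyclic (E)-allylic alcohol (racemic, one enantiomer drawn) | COc1ccc2cc1Oc1ccc(c(OCc3ccccc3)c1OC)CC/C=C/[C@@H](O)CC2 | intermediate
16 | O-benzyl-4,5-didehydrojuglanin A | COc1ccc2cc1Oc1ccc(c(OCc3ccccc3)c1OC)CC/C=C/C(=O)CC2 | intermediate
17 | juglanin A | COc1ccc2cc1Oc1ccc(c(O)c1OC)CCCCC(=O)CC2 | target

## Step count and risks

Total step count: 12. Longest linear sequence: 12 steps (1 to 17); the route is linear, with 3, 6 and 10 entering as commercial reagents.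

**Step 9 (key step).**
- What may go wrong: intermolecular reductive coupling and nickel-mediated alkyne oligomerisation may outpace closure of the bent 15-membered ring. Bond formation may also occur at the internal alkyne carbon, which contracts the ring and leaves an exocyclic methylene.
- Fallback: keep the C3–C4 disconnection but fix regiochemistry and geometry before ring closure. Setting out from 12, hydrozirconation with Cp2Zr(H)Cl and iodination with I2 should give the (E)-vinyl iodide acetal F1. Dilute aqueous HCl in THF releases the iodo aldehyde F2. A Nozaki–Hiyama–Kishi macrocyclisation (CrCl2 in excess, catalytic NiCl2, DMSO/THF, high dilution) adds the vinylchromium species to the aldehyde and gives the allylic alcohol directly. The fallback rejoins the route at 15 and makes step 10 unnecessary.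

**Step 2.**
- What may go wrong: transmetalation of the ortho-methoxy boronic acid is slow, so protodeboronation and homocoupling can consume it. Copper can be held by the salicylaldehyde unit, and some arylation at the chelated 2-hydroxyl may occur.
- Fallback: replace the oxidative boron coupling by a halide-based Ullmann ether synthesis. Setting out from 2, coupling with 4-bromo-2-iodoanisole (CuI, N,N-dimethylglycine, Cs2CO3, dioxane, 90 °C) should engage the C–I bond in preference to C–Br and return to the route at 4. No new intermediate is involved.

**Step 4.**
- What may go wrong: if oxidative addition into the electron-rich C–Br bond is slow, 1,2-addition of the alkylzinc to the aryl aldehyde and protodezincation can compete.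
- Fallback: remove the aldehyde first and change the organometallic. Setting out from 5, NaBH4 reduction gives the bromo benzyl alcohol F3. Hydroboration of 2-vinyl-1,3-dioxolane with 9-BBN gives the B-alkyl borane F4. A Suzuki–Miyaura coupling of the two (PdCl2(dppf), aq. K3PO4, DMF/THF, 60 °C) returns to the route at 8.

**Step 7.**
- What may go wrong: the electron-rich benzylic bromide can ionise and self-condense before or during alkylation, can homocouple by electron transfer, and the ambident anion can attack through its allenyl terminus.
- Fallback: avoid a benzylic electrophile altogether. Setting out from 7, a Horner–Wadsworth–Emmons reaction with triethyl phosphonoacetate (NaH, THF) gives the ethyl (E)-cinnamate F5. Conjugate reduction with NaBH4 and NiCl2·6H2O in EtOH gives the saturated ester F6. DIBAL-H at −78 °C gives the 3-arylpropanal F7. Seyferth–Gilbert homologation with dimethyl (1-diazo-2-oxopropyl)phosphonate (K2CO3, MeOH) returns to the route at 12. This costs one step more than the main sequence.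

## Further compounds

F1 | step 9 | 2-(2-{3-[3-(benzyloxy)-4-[(E)-4-iodobut-3-en-1-yl]-2-methoxyphenoxy]-4-methoxyphenyl}ethyl)-1,3-dioxolane | I/C=C/CCc1ccc(Oc2cc(CCC3OCCO3)ccc2OC)c(OC)c1OCc1ccccc1
F2 | step 9 | 3-{3-[3-(benzyloxy)-4-[(E)-4-iodobut-3-en-1-yl]-2-methoxyphenoxy]-4-methoxyphenyl}propanal | I/C=C/CCc1ccc(Oc2cc(CCC=O)ccc2OC)c(OC)c1OCc1ccccc1
F0 | step 2 | none | none
F3 | step 4 | [2-(benzyloxy)-4-(5-bromo-2-methoxyphenoxy)-3-methoxyphenyl]methanol | OCc1ccc(Oc2cc(Br)ccc2OC)c(OC)c1OCc1ccccc1
F4 | step 4 | 9-[2-(1,3-dioxolan-2-yl)ethyl]-9-borabicyclo[3.3.1]nonane | C1COC(O1)CCB1C2CCCC1CCC2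
F5 | step 7 | ethyl (E)-3-[2-(benzyloxy)-4-{5-[2-(1,3-dioxolan-2-yl)ethyl]-2-methoxyphenoxy}-3-methoxyphenyl]prop-2-enoate | CCOC(=O)/C=C/c1ccc(Oc2cc(CCC3OCCO3)ccc2OC)c(OC)c1OCc1ccccc1
F6 | step 7 | ethyl 3-[2-(benzyloxy)-4-{5-[2-(1,3-dioxolan-2-yl)ethyl]-2-methoxyphenoxy}-3-methoxyphenyl]propanoate | CCOC(=O)CCc1ccc(Oc2cc(CCC3OCCO3)ccc2OC)c(OC)c1OCc1ccccc1
F7 | step 7 | 3-[2-(benzyloxy)-4-{5-[2-(1,3-dioxolan-2-yl)ethyl]-2-methoxyphenoxy}-3-methoxyphenyl]propanal | O=CCCc1ccc(Oc2cc(CCC3OCCO3)ccc2OC)c(OC)c1OCc1ccccc1
A1 | alternative 1 | 10-{4-methoxy-3-[(4-methoxyfuran-3-yl)oxy]phenyl}-8-oxodec-2-ynal | COc1ccc(CCC(=O)CCCCC#CC=O)cc1Oc1cocc1OC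
A2 | alternative 1 | B3-formyl juglanin A | COc1ccc2cc1Oc1cc(C=O)c(c(O)c1OC)CCCCC(=O)CC2
A3 | alternative 2 | 1-[2-(4-{2-(benzyloxy)-3-methoxy-4-[(3-methoxybuta-1,3-dien-2-yl)oxy]phenyl}butyl)-1,3-dioxolan-2-yl]but-3-yn-2-one | C=C(OC)C(=C)Oc1ccc(CCCCC2(OCCO2)CC(=O)C#C)c(OCc2ccccc2)c1OC
A4 | alternative 2 | O-benzyl 1-oxo juglanin A 3-ethylene ketal | COc1ccc2cc1Oc1ccc(c(OCc3ccccc3)c1OC)CCCCC3(OCCO3)CC2=O
A5 | alternative 3 | 6-(hydroxymethyl)-2-methoxy-3-{2-methoxy-5-[(3Z)-3-(tert-butyldimethylsilyloxy)hexa-3,5-dien-1-yl]phenoxy}phenol | COc1ccc(CC/C(O[Si](C)(C)C(C)(C)C)=C/C=C)cc1Oc1ccc(CO)c(O)c1OC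
A6 | alternative 3 | 4,5-didehydro juglanin A | COc1ccc2cc1Oc1ccc(c(O)c1OC)CC/C=C/C(=O)CC2
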